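**Retrosynthetic overview**
1. Target ⇒ its hydroquinone diacetate; the last step only removes two aryl acetates.
2. (E)-Styrene C–C bond ⇒ Heck coupling of a vinyl carbinol with 2-bromo-1,4-phenylene diacetate (ring B).
3. Ring A–CH2 bond (key bond) ⇒ light-driven nickel/iridium deformylative arylation of a linalool-derived lactol with a 2,6-dimethyl aryl iodide; the lactol carbon leaves as formate.
4. Lactol ⇒ ozonolysis of (S)-linalool, which supplies the only stereocentre; aryl iodide ⇒ ortho-formylation and acetylation of 4-iodo-3,5-dimethylphenol.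
5. Rings: ring A and ring B are bought intact; the only ring made is the transient oxolane of the lactol (step 1), opened again in step 4.

Assumption: (S)-(+)-linalool (coriandrol) is bought in ≥95% ee; its carbinol carbon is never touched, so the ee of the target equals that of the lot used.

**Route**

Step 1
Reactants: 1 (S)-(+)-linalool, (3S)-3,7-dimethylocta-1,6-dien-3-ol
Product: 4 (5S)-5-ethenyl-5-methyloxolan-2-ol, via ozonide 2 (not isolated), via hydroxy aldehyde 3 (not isolated)
Conditions: O3, CH2Cl2, −78 °C (Sudan Red 7B end point); then Me2S, −78 °C to rt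
Reagents that add atoms: ozone, [O-][O+]=O
Why: Criegee ozonolysis with reductive work-up cleaves the electron-rich trisubstituted 6,7-alkene far faster than the monosubstituted vinyl group, and hydroxy aldehyde 3 closes spontaneously to lactol 4 (anomer mixture) with the S carbinol carbon of 1 untouched.

Step 2
Reactants: 5 4-iodo-3,5-dimethylphenol
Product: 7 6-hydroxy-3-iodo-2,4-dimethylbenzaldehyde, via hydroxymethylphenol 6 (not isolated)
Conditions: MgCl2, Et3N, (CH2O)n, MeCN, reflux; aq. HCl work-up
Reagents that add atoms: paraformaldehyde (formaldehyde), C=O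
Why: In this Casnati–Skattebøl ortho-formylation the magnesium phenoxide delivers formaldehyde to an ortho position (the two are equivalent, so one regioisomer forms) and a second formaldehyde oxidises 6 by hydride transfer, while the aryl iodide is inert.

Step 3
Reactants: 7 6-hydroxy-3-iodo-2,4-dimethylbenzaldehyde
Product: 8 2-formyl-4-iodo-3,5-dimethylphenyl acetate
Conditions: Ac2O, pyridine, DMAP (cat.), CH2Cl2, 0 °C to rt
Reagents that add atoms: acetic anhydride, CC(=O)OC(C)=O
Why: DMAP-catalysed O-acetylation masks the phenol so that it cannot be oxidised by, or quench, the photocatalyst in step 4.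

Step 4
Reactants: 4 (5S)-5-ethenyl-5-methyloxolan-2-ol (1.5 equiv); 8 2-formyl-4-iodo-3,5-dimethylphenyl acetate
Product: 10 6-hydroxy-3-[(3S)-3-hydroxy-3-methylpent-4-en-1-yl]-2,4-dimethylbenzaldehyde, via formate ester 9 (not isolated)
Conditions: [Ir(dF(CF3)ppy)2(5,5'-d(CF3)bpy)]PF6 (2 mol%), NiBr2(dme) (10 mol%), dtbbpy (12 mol%), 2,4,6-collidine (2 equiv), PhCF3/MeCN, 450 nm LEDs, 25 °C; then K2CO3 (1.5 equiv), MeOH, 0 °C to rt
Reagents that add atoms: none
Why: Proposed new method: deformylative C(sp3)–C(sp2) arylation of a lactol, in which the excited iridium photocatalyst and collidine remove the lactol O–H by proton-coupled electron transfer (PCET), the anomeric alkoxy radical opens by β-scission of the ring C2–C3 bond (driven by formation of the formate C=O) to the primary radical •CH2CH2C(CH3)(OCHO)CH=CH2, this small radical is captured by the divalent aryl-nickel iodide formed from 8, and reductive elimination from trivalent nickel forges the ring A–CH2 bond while the reduced photocatalyst returns nickel to its low-valent state; the carbinol carbon is a spectator and stays S, its oxygen being tied up first as lactol ether and then as formate so that it cannot itself enter PCET; the closest known reaction types are PCET ring-opening of cycloalkanols coupled to nickel-catalysed arylation of the remote radical and light-driven fragmentation of lactol alkoxy radicals to ω-functionalised alkyl formates, and what is untested is a lactol as radical source in a nickel arylation and the 2,6-disubstituted aryl iodide partner; the in-pot methanolysis removes the allylic formate (which would ionise with zerovalent palladium in step 6) and the aryl acetate.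

Step 5
Reactants: 11 2-bromobenzene-1,4-diol (bromohydroquinone)
Product: 12 2-bromo-1,4-phenylene diacetate
Conditions: Ac2O, pyridine, DMAP (cat.), CH2Cl2, rt
Reagents that add atoms: acetic anhydride, CC(=O)OC(C)=O
Why: Standard O-acetylation keeps the hydroquinone from oxidising or binding palladium in step 6 and blocks attack of the ortho oxygen on the allylic carbinol.

Step 6
Reactants: 10 6-hydroxy-3-[(3S)-3-hydroxy-3-methylpent-4-en-1-yl]-2,4-dimethylbenzaldehyde; 12 2-bromo-1,4-phenylene diacetate (1.2 equiv)
Product: 13 2-[(1E,3S)-5-(3-formyl-4-hydroxy-2,6-dimethylphenyl)-3-hydroxy-3-methylpent-1-en-1-yl]-1,4-phenylene diacetate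
Conditions: Pd(OAc)2 (5 mol%), P(o-tol)3 (10 mol%), Et3N, MeCN, 85 °C, Ar
Reagents that add atoms: none
Why: In this Mizoroki–Heck reaction the aryl-palladium adds to the terminal vinyl carbon and β-hydride elimination can only give the conjugated E-alkene because the carbinol carbon bears no hydrogen (so no ketone forms), the stereocentre is not involved, and any acetyl migration to the ring A phenol is harmless because step 7 removes all acetates.

Step 7
Reactants: 13 2-[(1E,3S)-5-(3-formyl-4-hydroxy-2,6-dimethylphenyl)-3-hydroxy-3-methylpent-1-en-1-yl]-1,4-phenylene diacetate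
Product: 14 3-[(3S,4E)-5-(2,5-dihydroxyphenyl)-3-hydroxy-3-methylpent-4-en-1-yl]-6-hydroxy-2,4-dimethylbenzaldehyde
Conditions: K2CO3 (0.3 equiv), degassed MeOH, 0 °C, Ar; pH 6 phosphate buffer quench
Reagents that add atoms: none
Why: Zemplén-type transesterification cleaves both aryl acetates at 0 °C without touching the aldehyde or the tertiary allylic alcohol, and the oxygen-free, acid-free conditions avoid quinone formation and chromene closure of the ortho-hydroxystyryl carbinol.

**Compound list**
1 | (S)-(+)-linalool, (3S)-3,7-dimethylocta-1,6-dien-3-ol | CC(C)=CCC[C@](C)(O)C=C | starting material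
2 | 5-[(3S)-3-hydroxy-3-methylpent-4-en-1-yl]-3,3-dimethyl-1,2,4-trioxolane (ozonide, epimer mixture at the ring carbon) | CC1(C)OOC(CC[C@](C)(O)C=C)O1 | intermediate
3 | (4S)-4-hydroxy-4-methylhex-5-enal | O=CCC[C@](C)(O)C=C | intermediate
4 | (5S)-5-ethenyl-5-methyloxolan-2-ol (lactol, anomer mixture) | OC1CC[C@@](C)(C=C)O1 | intermediate
5 | 4-iodo-3,5-dimethylphenol | Cc1cc(O)cc(C)c1I | starting material
6 | 2-(hydroxymethyl)-4-iodo-3,5-dimethylphenol | Cc1cc(O)c(CO)c(C)c1I | intermediate
7 | 6-hydroxy-3-iodo-2,4-dimethylbenzaldehyde | Cc1cc(O)c(C=O)c(C)c1I | intermediate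
8 | 2-formyl-4-iodo-3,5-dimethylphenyl acetate | Cc1cc(OC(C)=O)c(C=O)c(C)c1I | intermediate
9 | (3S)-1-(4-acetoxy-3-formyl-2,6-dimethylphenyl)-3-methylpent-4-en-3-yl formate | Cc1cc(OC(C)=O)c(C=O)c(C)c1CC[C@](C)(OC=O)C=C | intermediate
10 | 6-hydroxy-3-[(3S)-3-hydroxy-3-methylpent-4-en-1-yl]-2,4-dimethylbenzaldehyde | Cc1cc(O)c(C=O)c(C)c1CC[C@](C)(O)C=C | intermediate
11 | 2-bromobenzene-1,4-diol | Oc1ccc(O)c(Br)c1 | starting material
12 | 2-bromo-1,4-phenylene diacetate | CC(=O)Oc1ccc(OC(C)=O)c(Br)c1 | intermediate
13 | 2-[(1E,3S)-5-(3-formyl-4-hydroxy-2,6-dimethylphenyl)-3-hydroxy-3-methylpent-1-en-1-yl]-1,4-phenylene diacetate | Cc1cc(O)c(C=O)c(C)c1CC[C@](C)(O)/C=C/c1cc(OC(C)=O)ccc1OC(C)=O | intermediate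
14 | 3-[(3S,4E)-5-(2,5-dihydroxyphenyl)-3-hydroxy-3-methylpent-4-en-1-yl]-6-hydroxy-2,4-dimethylbenzaldehyde | Cc1cc(O)c(C=O)c(C)c1CC[C@](C)(O)/C=C/c1cc(O)ccc1O | target

**Step count and risks**
Total steps: 7. Longest linear sequence: 5 (steps 2, 3, 4, 6, 7, from 5); the branch from linalool is 4 steps (1, 4, 6, 7).

Step 4 (the proposed new step). It can fail through inefficient PCET on the lactol once iodide builds up, or through slow radical capture at the di-ortho-substituted aryl nickel. The fallback uses known chemistry, sets out from 4 and rejoins the route at 9. Lactol 4 is fragmented under Suárez conditions (PhI(OAc)2, I2, CH2Cl2, visible light, rt), the same alkoxy-radical β-scission now ended by iodine transfer, to give (3S)-5-iodo-3-methylpent-1-en-3-yl formate F1. Zinc insertion (Zn dust, LiCl, THF, 25 °C) gives [(3S)-3-(formyloxy)-3-methylpent-4-en-1-yl]zinc iodide F2. Negishi coupling of F2 with 8 (Pd(OAc)2, SPhos, THF, rt, with excess 8 so that oxidative addition to the aryl iodide outruns ionisation of the allylic formate) gives 9, which is methanolysed as in step 4 (K2CO3, MeOH) to 10.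

Step 6. It can fail through slow insertion of the hindered vinyl carbinol or through loss of acetate from 12 and catalyst poisoning by the freed hydroquinone. The fallback sets out from 10 and 12 and rejoins at 13. Stille vinylation of 12 (tributyl(vinyl)stannane, Pd(PPh3)4, toluene, 100 °C) gives 2-ethenyl-1,4-phenylene diacetate F3. Cross-metathesis of excess F3 with 10 (second-generation Hoveyda–Grubbs catalyst, CH2Cl2, 40 °C) gives 13 as the E-alkene, since the tertiary allylic alcohol does not homodimerise.

Step 7. It can fail through air oxidation of the hydroquinone to the quinone under base. The fallback replaces the base-labile acetates by fluoride-labile silyl ethers; it sets out from 11 and 10 and rejoins at 14. Silylation of 11 (TBSCl, imidazole, DMF, rt) gives 2-bromo-1,4-bis(tert-butyldimethylsilyloxy)benzene F4. Heck coupling of F4 with 10 under the step 6 conditions gives 3-[(3S,4E)-5-[2,5-bis(tert-butyldimethylsilyloxy)phenyl]-3-hydroxy-3-methylpent-4-en-1-yl]-6-hydroxy-2,4-dimethylbenzaldehyde F5. KHF2 in MeOH at rt then cleaves both aryl silyl ethers under weakly acidic conditions to give 14.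

**Further compounds**
F1 | step 4 | (3S)-5-iodo-3-methylpent-1-en-3-yl formate | ICC[C@](C)(OC=O)C=C
F2 | step 4 | [(3S)-3-(formyloxy)-3-methylpent-4-en-1-yl]zinc iodide | I[Zn]CC[C@](C)(OC=O)C=C
F3 | step 6 | 2-ethenyl-1,4-phenylene diacetate | C=Cc1cc(OC(C)=O)ccc1OC(C)=O
F4 | step 7 | 2-bromo-1,4-bis(tert-butyldimethylsilyloxy)benzene | CC(C)(C)[Si](C)(C)Oc1ccc(O[Si](C)(C)C(C)(C)C)c(Br)c1
F5 | step 7 | 3-[(3S,4E)-5-[2,5-bis(tert-butyldimethylsilyloxy)phenyl]-3-hydroxy-3-methylpent-4-en-1-yl]-6-hydroxy-2,4-dimethylbenzaldehyde | Cc1cc(O)c(C=O)c(C)c1CC[C@](C)(O)/C=C/c1cc(O[Si](C)(C)C(C)(C)C)ccc1O[Si](C)(C)C(C)(C)C
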